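## Retrosynthetic overview

- The route rests on one feature of the cyclohexene ring: C3 is the α-carbon of an acrylate-type unit (C2=C3–C7, C7 at the carboxyl level) and its neighbour C4 is a carbinol, while the oxygenated C1, C6 and C5 carry the configuration of C2, C3 and C4 of D-arabinose.
- Endgame: target 19 from the cis-5,6-diol 16 through a cyclic orthobenzoate that puts the benzoyl group on O5; the C1 acetate and C7 benzoate come from stepwise acylation after ester reduction, with O4 held as a silyl ether.
- Key disconnection C3–C4: cyclohexene ester 10 from the acyclic enoate aldehyde 7 by a PMe3-catalysed intramolecular Morita–Baylis–Hillman reaction.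
- Aldehyde 7 from D-arabinose 1: 3,4-acetonide, Wittig homologation at the sugar C1, bis-silylation, oxidative unmasking of the primary position.
- Ring order: dioxolane at the sugar stage (step 1), then the six-membered carbocycle (step 5); the dioxolane is opened again in step 11.

Key step: step 5

Remark on the chemistry: ring locants are C1 (acetoxy carbon of the target), C2=C3, C4, C5, C6, with C7 the exocyclic carbon on C3; α is the face of O1 and O4, β the face of O5 and O6. The C1 oxygen is carried as a triethylsilyl ether so that it can later be freed in the presence of a C4 tert-butyldimethylsilyl ether. Lactol 2 is an anomeric mixture, and any Z-enoate from step 2 is carried on because phosphine addition in step 5 erases the alkene geometry.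

## Route

Step 1
Reactants: 1 D-arabinose
Product: 2 3,4-O-isopropylidene-D-arabinopyranose (anomeric mixture)
Conditions: Me2C(OMe)2, TsOH·H2O (cat.), DMF, rt; Et3N quench
Reagents that add atoms: 2,2-dimethoxypropane, COC(C)(C)OC
Why: Acid-catalysed transacetalisation (acetonide formation) engages the only cis-vicinal diol of the pyranose, O3/O4, and leaves the anomeric and C2 hydroxyls free without touching a stereocentre.

Step 2
Reactants: 2 3,4-O-isopropylidene-D-arabinopyranose; 3 methyl (triphenylphosphoranylidene)acetate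
Product: 4 methyl (E)-2,3-dideoxy-5,6-O-isopropylidene-D-arabino-hept-2-enonate (4-OH and 7-OH free)
Conditions: 3 (1.3 equiv), PhCO2H (cat.), CH2Cl2, reflux
Reagents that add atoms: methyl (triphenylphosphoranylidene)acetate (compound 3), COC(=O)C=P(c1ccccc1)(c1ccccc1)c1ccccc1
Why: Wittig olefination of the open-chain aldehyde form of the lactol with the stabilised ylide should give mainly the E-enoate, the aprotic medium and mild acid catalysis limiting oxa-Michael closure by the primary hydroxyl and lactonisation of any Z isomer.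

Step 3
Reactants: 4 methyl (E)-2,3-dideoxy-5,6-O-isopropylidene-D-arabino-hept-2-enonate
Product: 5 methyl (E)-2,3-dideoxy-5,6-O-isopropylidene-4,7-bis-O-(triethylsilyl)-D-arabino-hept-2-enonate
Conditions: TESCl (2.4 equiv), imidazole, DMAP (cat.), CH2Cl2, 0 °C to rt
Reagents that add atoms: chlorotriethylsilane, CC[Si](Cl)(CC)CC
Why: Silyl ether formation with excess TESCl/imidazole caps both the primary and the allylic secondary hydroxyl under conditions too mild to trigger conjugate addition.

Step 4
Reactants: 5 methyl (E)-2,3-dideoxy-5,6-O-isopropylidene-4,7-bis-O-(triethylsilyl)-D-arabino-hept-2-enonate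
Product: 7 methyl (2E,4R,5R,6S)-5,6-(isopropylidenedioxy)-7-oxo-4-(triethylsilyloxy)hept-2-enoate, via alkoxydimethylsulfonium chloride 6 (not isolated)
Conditions: (COCl)2, DMSO, CH2Cl2, −78 to −40 °C; then i-Pr2NEt, −78 to 0 °C; used crude
Reagents that add atoms: none
Why: Under Swern conditions a primary triethylsilyl ether is cleaved by the chlorosulfonium reagent and oxidised in the same flask while the hindered secondary triethylsilyl ether survives (chemoselective Swern oxidation of a primary TES ether), and the hindered amine at low temperature should keep the α-alkoxy aldehyde centre from epimerising.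

Step 5
Reactants: 7 methyl (2E,4R,5R,6S)-5,6-(isopropylidenedioxy)-7-oxo-4-(triethylsilyloxy)hept-2-enoate
Product: 10 methyl (1R,4S,5R,6R)-4-hydroxy-5,6-(isopropylidenedioxy)-1-(triethylsilyloxy)cyclohex-2-ene-3-carboxylate, via phosphonium enolate zwitterion 8 (not isolated), via phosphonium aldolate zwitterion 9 (not isolated)
Conditions: PMe3 (0.5 equiv), THF/t-BuOH (1:1), 0.02 M, 0 °C to rt, Ar
Reagents that add atoms: none
Why: PMe3 adds reversibly to C2 of the enoate to give zwitterion 8, whose ester enolate carbon C3 attacks the C4 aldehyde to give aldolate 9; proton transfer and E1cB loss of PMe3 then restore the C2=C3 alkene, which is the phosphine-catalysed intramolecular Morita–Baylis–Hillman reaction known for formyl-tethered enoates. The six-membered carbocycle closes by a 6-(enolexo)-exo-trig aldol cyclisation that forms the C3–C4 bond. The new stereocentre C4 is controlled by C5 of the cis-fused dioxolane: in the chair-like transition state that keeps the C1 silyloxy group equatorial, the aldehyde C=O lies antiperiplanar to the C5–O bond (dipole-minimised, Cornforth-type), so O4 and O5 develop trans-diaxial and the hydroxyl should end trans to O5 (4S). The step needs this facial selectivity, cyclisation in preference to intermolecular coupling (secured by the six-membered tether and dilution), and no epimerisation at C5 (PMe3 is a weak Brønsted base and the aldehyde is used fresh). Because phosphine addition removes the alkene geometry, any Z isomer of 7 should converge on the same product.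

Step 6
Reactants: 10 methyl (1R,4S,5R,6R)-4-hydroxy-5,6-(isopropylidenedioxy)-1-(triethylsilyloxy)cyclohex-2-ene-3-carboxylate
Product: 11 methyl 4-(tert-butyldimethylsilyloxy)-5,6-(isopropylidenedioxy)-1-(triethylsilyloxy)cyclohex-2-ene-3-carboxylate (1α,4α,5β,6β; configuration of 10)
Conditions: TBSOTf (1.3 equiv), 2,6-lutidine, CH2Cl2, −78 to 0 °C
Reagents that add atoms: tert-butyldimethylsilyl trifluoromethanesulfonate, CC(C)(C)[Si](C)(C)OS(=O)(=O)C(F)(F)F
Why: Silyl ether formation with the silyl triflate and a non-nucleophilic base is fast on the hindered allylic alcohol at low temperature, which leaves the triethylsilyl ether and acetonide in place and installs the bulky C4 group that later biases the ring conformation.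

Step 7
Reactants: 11 methyl 4-(tert-butyldimethylsilyloxy)-5,6-(isopropylidenedioxy)-1-(triethylsilyloxy)cyclohex-2-ene-3-carboxylate
Product: 12 [4-(tert-butyldimethylsilyloxy)-5,6-(isopropylidenedioxy)-1-(triethylsilyloxy)cyclohex-2-en-3-yl]methanol (1α,4α,5β,6β)
Conditions: i-Bu2AlH (2.5 equiv), CH2Cl2, −78 °C; aq. KNaC4H4O6 work-up
Reagents that add atoms: none
Why: i-Bu2AlH at −78 °C reduces the conjugated methyl ester by 1,2-hydride delivery (DIBAL reduction of an enoate to the allylic alcohol) without affecting the silyl ethers, the acetonide or the alkene.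

Step 8
Reactants: 12 [4-(tert-butyldimethylsilyloxy)-5,6-(isopropylidenedioxy)-1-(triethylsilyloxy)cyclohex-2-en-3-yl]methanol
Product: 13 [4-(tert-butyldimethylsilyloxy)-5,6-(isopropylidenedioxy)-1-(triethylsilyloxy)cyclohex-2-en-3-yl]methyl benzoate (1α,4α,5β,6β)
Conditions: BzCl, pyridine, DMAP (cat.), CH2Cl2, 0 °C
Reagents that add atoms: benzoyl chloride, O=C(Cl)c1ccccc1
Why: Nucleophile-catalysed esterification of the only free hydroxyl, the primary allylic C7 alcohol, is straightforward.

Step 9
Reactants: 13 [4-(tert-butyldimethylsilyloxy)-5,6-(isopropylidenedioxy)-1-(triethylsilyloxy)cyclohex-2-en-3-yl]methyl benzoate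
Product: 14 [4-(tert-butyldimethylsilyloxy)-1-hydroxy-5,6-(isopropylidenedioxy)cyclohex-2-en-3-yl]methyl benzoate (1α,4α,5β,6β)
Conditions: HF·pyridine, pyridine, THF, 0 °C
Reagents that add atoms: none
Why: Buffered HF·pyridine cleaves a secondary triethylsilyl ether far faster than the more hindered tert-butyldimethylsilyl ether at C4 (selective fluoride-mediated desilylation) and spares the acetonide and the benzoate.

Step 10
Reactants: 14 [4-(tert-butyldimethylsilyloxy)-1-hydroxy-5,6-(isopropylidenedioxy)cyclohex-2-en-3-yl]methyl benzoate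
Product: 15 [1-acetoxy-4-(tert-butyldimethylsilyloxy)-5,6-(isopropylidenedioxy)cyclohex-2-en-3-yl]methyl benzoate (1α,4α,5β,6β)
Conditions: Ac2O, pyridine, DMAP (cat.), CH2Cl2, 0 °C to rt
Reagents that add atoms: acetic anhydride, CC(=O)OC(C)=O
Why: DMAP-catalysed acetylation of the single free secondary hydroxyl engages only the O–H bond, so C1 keeps its configuration.

Step 11
Reactants: 15 [1-acetoxy-4-(tert-butyldimethylsilyloxy)-5,6-(isopropylidenedioxy)cyclohex-2-en-3-yl]methyl benzoate
Product: 16 [1-acetoxy-4-(tert-butyldimethylsilyloxy)-5,6-dihydroxycyclohex-2-en-3-yl]methyl benzoate (1α,4α,5β,6β)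
Conditions: TFA/H2O (9:1), CH2Cl2, 0 °C, short reaction time; NaHCO3 quench
Reagents that add atoms: none
Why: Brønsted-acid acetal hydrolysis releases the cis-5,6-diol, the short exposure at 0 °C being chosen so that the hindered C4 silyl ether and the two allylic esters survive without acyl shift.

Step 12
Reactants: 16 [1-acetoxy-4-(tert-butyldimethylsilyloxy)-5,6-dihydroxycyclohex-2-en-3-yl]methyl benzoate
Product: 18 [1-acetoxy-5-benzoyloxy-4-(tert-butyldimethylsilyloxy)-6-hydroxycyclohex-2-en-3-yl]methyl benzoate (1α,4α,5β,6β), via cyclic orthobenzoate 17 (not isolated)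
Conditions: PhC(OMe)3, CSA (cat.), MeCN, rt; then AcOH/H2O (4:1), rt
Reagents that add atoms: trimethyl orthobenzoate, COC(OC)(OC)c1ccccc1; water, O
Why: Acid-catalysed orthoester exchange closes a five-membered orthobenzoate on the cis-5,6-diol and its mild hydrolysis follows the axial-ester rule of cyclic orthoester opening, the C4 silyloxy group sitting pseudoaxial to escape A(1,2) strain with the C3 substituent so that the trans C5 oxygen is axial and should receive the benzoyl group while the equatorial C6 hydroxyl is set free.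

Step 13
Reactants: 18 [1-acetoxy-5-benzoyloxy-4-(tert-butyldimethylsilyloxy)-6-hydroxycyclohex-2-en-3-yl]methyl benzoate
Product: 19 (1R,4S,5R,6S)-1-acetoxy-5-benzoyloxy-3-(benzoyloxymethyl)cyclohex-2-ene-4,6-diol (route locants; the target)
Conditions: HF·pyridine, THF, 0 °C to rt
Reagents that add atoms: none
Why: Fluoride-mediated desilylation with acidic HF·pyridine removes the last silyl ether without the basic conditions that would move acyl groups among O1, O4, O5 and O6.

## Compound list

1 | D-arabinose | O=C[C@@H](O)[C@H](O)[C@H](O)CO | starting material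
2 | 3,4-O-isopropylidene-D-arabinopyranose (anomeric mixture) | OC1OC[C@H]2OC(C)(C)O[C@H]2[C@@H]1O | intermediate
3 | methyl (triphenylphosphoranylidene)acetate | COC(=O)C=P(c1ccccc1)(c1ccccc1)c1ccccc1 | starting material
4 | methyl (E)-2,3-dideoxy-5,6-O-isopropylidene-D-arabino-hept-2-enonate | COC(=O)/C=C/[C@@H](O)[C@@H]1OC(C)(C)O[C@@H]1CO | intermediate
5 | methyl (E)-2,3-dideoxy-5,6-O-isopropylidene-4,7-bis-O-(triethylsilyl)-D-arabino-hept-2-enonate | COC(=O)/C=C/[C@@H](O[Si](CC)(CC)CC)[C@@H]1OC(C)(C)O[C@@H]1CO[Si](CC)(CC)CC | intermediate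
6 | C7 alkoxydimethylsulfonium chloride of the mono-TES enoate (not isolated) | COC(=O)/C=C/[C@@H](O[Si](CC)(CC)CC)[C@@H]1OC(C)(C)O[C@@H]1CO[S+](C)C.[Cl-] | intermediate
7 | methyl (2E,4R,5R,6S)-5,6-(isopropylidenedioxy)-7-oxo-4-(triethylsilyloxy)hept-2-enoate | COC(=O)/C=C/[C@@H](O[Si](CC)(CC)CC)[C@@H]1OC(C)(C)O[C@@H]1C=O | intermediate
8 | C2 trimethylphosphonium ester enolate zwitterion (C2 epimers; not isolated) | COC([O-])=CC([P+](C)(C)C)[C@@H](O[Si](CC)(CC)CC)[C@@H]1OC(C)(C)O[C@@H]1C=O | intermediate
9 | cyclised C2 trimethylphosphonium C4 alkoxide zwitterion (C2/C3 epimers; not isolated) | CC[Si](CC)(CC)O[C@@H]1C([P+](C)(C)C)C(C(=O)OC)[C@H]([O-])[C@H]2OC(C)(C)O[C@@H]12 | intermediate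
10 | methyl (1R,4S,5R,6R)-4-hydroxy-5,6-(isopropylidenedioxy)-1-(triethylsilyloxy)cyclohex-2-ene-3-carboxylate | CC[Si](CC)(CC)O[C@@H]1C=C(C(=O)OC)[C@H](O)[C@H]2OC(C)(C)O[C@@H]12 | intermediate
11 | methyl 4-(tert-butyldimethylsilyloxy)-5,6-(isopropylidenedioxy)-1-(triethylsilyloxy)cyclohex-2-ene-3-carboxylate (1α,4α,5β,6β) | CC[Si](CC)(CC)O[C@@H]1C=C(C(=O)OC)[C@H](O[Si](C)(C)C(C)(C)C)[C@H]2OC(C)(C)O[C@@H]12 | intermediate
12 | [4-(tert-butyldimethylsilyloxy)-5,6-(isopropylidenedioxy)-1-(triethylsilyloxy)cyclohex-2-en-3-yl]methanol (1α,4α,5β,6β) | CC[Si](CC)(CC)O[C@@H]1C=C(CO)[C@H](O[Si](C)(C)C(C)(C)C)[C@H]2OC(C)(C)O[C@@H]12 | intermediate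
13 | [4-(tert-butyldimethylsilyloxy)-5,6-(isopropylidenedioxy)-1-(triethylsilyloxy)cyclohex-2-en-3-yl]methyl benzoate (1α,4α,5β,6β) | CC[Si](CC)(CC)O[C@@H]1C=C(COC(=O)c3ccccc3)[C@H](O[Si](C)(C)C(C)(C)C)[C@H]2OC(C)(C)O[C@@H]12 | intermediate
14 | [4-(tert-butyldimethylsilyloxy)-1-hydroxy-5,6-(isopropylidenedioxy)cyclohex-2-en-3-yl]methyl benzoate (1α,4α,5β,6β) | O[C@@H]1C=C(COC(=O)c3ccccc3)[C@H](O[Si](C)(C)C(C)(C)C)[C@H]2OC(C)(C)O[C@@H]12 | intermediate
15 | [1-acetoxy-4-(tert-butyldimethylsilyloxy)-5,6-(isopropylidenedioxy)cyclohex-2-en-3-yl]methyl benzoate (1α,4α,5β,6β) | CC(=O)O[C@@H]1C=C(COC(=O)c3ccccc3)[C@H](O[Si](C)(C)C(C)(C)C)[C@H]2OC(C)(C)O[C@@H]12 | intermediate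
16 | [1-acetoxy-4-(tert-butyldimethylsilyloxy)-5,6-dihydroxycyclohex-2-en-3-yl]methyl benzoate (1α,4α,5β,6β) | CC(=O)O[C@@H]1C=C(COC(=O)c2ccccc2)[C@H](O[Si](C)(C)C(C)(C)C)[C@@H](O)[C@H]1O | intermediate
17 | 5,6-O-(α-methoxybenzylidene) cyclic orthobenzoate of 16 (orthoester carbon epimers; not isolated) | CC(=O)O[C@@H]1C=C(COC(=O)c3ccccc3)[C@H](O[Si](C)(C)C(C)(C)C)[C@H]2OC(OC)(c3ccccc3)O[C@@H]12 | intermediate
18 | [1-acetoxy-5-benzoyloxy-4-(tert-butyldimethylsilyloxy)-6-hydroxycyclohex-2-en-3-yl]methyl benzoate (1α,4α,5β,6β) | CC(=O)O[C@@H]1C=C(COC(=O)c2ccccc2)[C@H](O[Si](C)(C)C(C)(C)C)[C@@H](OC(=O)c2ccccc2)[C@H]1O | intermediate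
19 | (1R,4S,5R,6S)-1-acetoxy-5-benzoyloxy-3-(benzoyloxymethyl)cyclohex-2-ene-4,6-diol (route locants) | CC(=O)O[C@@H]1C=C(COC(=O)c2ccccc2)[C@H](O)[C@@H](OC(=O)c2ccccc2)[C@H]1O | target

## Step count and risks

Total step count: 13. Longest linear sequence: 13 steps from D-arabinose.

Steps most likely to fail:

1. Step 5. Phosphine addition at the hindered C2 may be slow, leaving time for epimerisation at C5 or oligomerisation, and the facial selectivity at C4 may be poor. Fallback: set out from 7 and replace the catalytic reaction by a stoichiometric tandem Michael–aldol. PhSLi (from PhSH and n-BuLi, THF, −78 to −20 °C) should add to C2, and the lithium ester enolate should close onto the C4 aldehyde to give the 2-phenylthio-4-hydroxy cyclohexanecarboxylate F1. Oxidation at sulfur (mCPBA, 1 equiv, CH2Cl2, −78 °C) would give the sulfoxide F2. Its thermal syn-elimination toward the acidic C3–H (toluene, 80 °C, CaCO3) would regenerate the C2=C3 alkene and return to the route at 10.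

2. Step 12. The orthoester may open toward the C6 ester if the ring does not hold the C5 oxygen axial, or the benzoyl group may shift from O5 to O6 during hydrolysis. Fallback: set out from 16 and tell the two hydroxyls apart by silylation. TESCl, imidazole, CH2Cl2, −20 °C should cap the equatorial, less hindered C6 hydroxyl to give the C6 triethylsilyl ether F3. Benzoylation of the remaining C5 hydroxyl (BzCl, DMAP, pyridine, rt) would give the C5 benzoate F4. HF·pyridine in THF would then remove both silyl groups and return to the route at 19.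

3. Step 11. The C4 silyl ether may be partly lost, or an acyl group may shift, under the aqueous acid. Fallback: set out from 15 and remove acetonide and silyl ether together (TFA/H2O 4:1, rt) to give the 4,5,6-triol F5. PhC(OMe)3 with catalytic CSA should then engage only the cis-5,6-diol as the cyclic orthobenzoate F6, since the trans-4,5 pair cannot bridge a five-membered orthoester comfortably. Aqueous AcOH should open it to the axial C5 benzoate, again relying on the pseudoaxial preference of the C4 oxygen, and return to the route at 19.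

## Further compounds

F1 | step 5 | methyl 4-hydroxy-5,6-(isopropylidenedioxy)-2-(phenylthio)-1-(triethylsilyloxy)cyclohexane-3-carboxylate (C2/C3 epimers) | CC[Si](CC)(CC)O[C@@H]1C(Sc3ccccc3)C(C(=O)OC)[C@H](O)[C@H]2OC(C)(C)O[C@@H]12
F2 | step 5 | methyl 4-hydroxy-5,6-(isopropylidenedioxy)-2-(phenylsulfinyl)-1-(triethylsilyloxy)cyclohexane-3-carboxylate (C2/C3/S epimers) | CC[Si](CC)(CC)O[C@@H]1C(S(=O)c3ccccc3)C(C(=O)OC)[C@H](O)[C@H]2OC(C)(C)O[C@@H]12
F3 | step 12 | [1-acetoxy-4-(tert-butyldimethylsilyloxy)-5-hydroxy-6-(triethylsilyloxy)cyclohex-2-en-3-yl]methyl benzoate (1α,4α,5β,6β) | CC(=O)O[C@@H]1C=C(COC(=O)c2ccccc2)[C@H](O[Si](C)(C)C(C)(C)C)[C@@H](O)[C@H]1O[Si](CC)(CC)CC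
F4 | step 12 | [1-acetoxy-5-benzoyloxy-4-(tert-butyldimethylsilyloxy)-6-(triethylsilyloxy)cyclohex-2-en-3-yl]methyl benzoate (1α,4α,5β,6β) | CC(=O)O[C@@H]1C=C(COC(=O)c2ccccc2)[C@H](O[Si](C)(C)C(C)(C)C)[C@@H](OC(=O)c2ccccc2)[C@H]1O[Si](CC)(CC)CC
F5 | step 11 | (1-acetoxy-4,5,6-trihydroxycyclohex-2-en-3-yl)methyl benzoate (1α,4α,5β,6β) | CC(=O)O[C@@H]1C=C(COC(=O)c2ccccc2)[C@H](O)[C@@H](O)[C@H]1O
F6 | step 11 | 5,6-O-(α-methoxybenzylidene) cyclic orthobenzoate of F5 (orthoester carbon epimers) | CC(=O)O[C@@H]1C=C(COC(=O)c3ccccc3)[C@H](O)[C@H]2OC(OC)(c3ccccc3)O[C@@H]12
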